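**Plan**

Numbering: lactone O1, C2–C6; side chain C1'–C10'. The cis C1'=C2' alkene lies between the oxygen-bearing carbons C6 and C4'. One silicon atom bridging O6 and O4' therefore puts Si, O, C6, C1', C2', C3', C4' and O into an eight-membered ring.
Cuts: O1–C2 and C3=C4 (lactone); C1'=C2' (tethered metathesis); C7'–C8' (aldol), C5'–C6' and C2'–C3' (two epoxide openings) in fragment A; C6–C1' (vinyl addition) in fragment B.
Forward: fragment A (C2'–C10', steps 1–8) and fragment B (C4–C6 plus C1', steps 9–12) are joined through iPr2Si (step 13). The eight-membered silaketal ring closes first (step 14), C3 and C2 are then added, and the six-membered lactone closes last as silicon leaves (step 18).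
Stereochemistry: C4' comes from (S)-epichlorohydrin and C8' from 1,5-anti boron aldol induction by C4'. C6' comes from 1,3-anti Evans–Tishchenko hydride delivery from O8', which also places the acetate, and C6 from a Sharpless kinetic resolution. C1'=C2' is cis because of the ring, and C3=C4 is cis from Still–Gennari olefination.

Key step: step 14

Remark: descriptors are those of the compound named. C6' reads S in 24–28 only because O4' then carries silicon; its spatial arrangement never changes.

**Fragment A**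

Step 1
Reactants: 1 2-methyl-1,3-dithiane; 2 (S)-epichlorohydrin
Product: 5 (S)-2-methyl-2-(oxiran-2-ylmethyl)-1,3-dithiane, via 2-lithio-2-methyl-1,3-dithiane 3 (not isolated), via lithium chlorohydrin alkoxide 4 (not isolated)
Conditions: nBuLi, THF, −30 °C; then 2, −78 °C to rt
Reagents that add atoms: none
Why: Corey–Seebach dithiane alkylation in which the lithiated dithiane opens the unsubstituted epoxide carbon of 2 (SN2, forms C5'–C6') and the released alkoxide displaces chloride on warming, so the C–O bond at the stereocentre is never broken and this centre becomes C4'.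

Step 2
Reactants: 5 (S)-2-methyl-2-(oxiran-2-ylmethyl)-1,3-dithiane; 6 vinylmagnesium bromide
Product: 7 (2R)-1-(2-methyl-1,3-dithian-2-yl)pent-4-en-2-ol
Conditions: CuI (10 mol %), THF, −40 to −10 °C; aq NH4Cl
Reagents that add atoms: none
Why: Copper-catalysed Grignard opening of a terminal epoxide at its CH2 terminus forms C2'–C3', leaves C4' untouched and tolerates the thioketal.

Step 3
Reactants: 7 (2R)-1-(2-methyl-1,3-dithian-2-yl)pent-4-en-2-ol
Product: 8 2-{(2R)-2-[(4-methoxybenzyl)oxy]pent-4-en-1-yl}-2-methyl-1,3-dithiane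
Conditions: NaH, PMBCl, nBu4NI (cat.), DMF, 0 °C to rt
Reagents that add atoms: 4-methoxybenzyl chloride, COc1ccc(CCl)cc1
Why: Williamson etherification, with a benzyl-type rather than a silyl ether chosen at O4' because that is what transmits 1,5-induction in step 5.

Step 4
Reactants: 8 2-{(2R)-2-[(4-methoxybenzyl)oxy]pent-4-en-1-yl}-2-methyl-1,3-dithiane
Product: 9 (4R)-4-[(4-methoxybenzyl)oxy]hept-6-en-2-one
Conditions: MeI, CaCO3, MeCN/H2O (9:1), 45 °C
Reagents that add atoms: water, O
Why: Alkylative dithiane hydrolysis, in which S-methylation makes sulfur a leaving group and water traps the thionium ion, under near-neutral conditions that should spare the PMB ether and the terminal alkene and avoid β-elimination.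

Step 5
Reactants: 9 (4R)-4-[(4-methoxybenzyl)oxy]hept-6-en-2-one; 10 3-phenylpropanal
Product: 12 (3R,7R)-3-hydroxy-7-[(4-methoxybenzyl)oxy]-1-phenyldec-9-en-5-one, via dibutylboron enolate 11 (not isolated)
Conditions: Bu2BOTf, iPr2NEt, Et2O, −78 °C; then 10, −78 °C; MeOH, pH 7 buffer, 30 % H2O2, 0 °C
Reagents that add atoms: none
Why: Boron aldol addition of a β-alkoxy methyl ketone with 1,5-anti induction, where enolisation on the methyl side gives 11, which should add to 10 through a boat-like transition state with a formyl C–H contact to the PMB-ether oxygen, forming C7'–C8' and setting C8' (R) anti to C4'.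

Step 6
Reactants: 12 (3R,7R)-3-hydroxy-7-[(4-methoxybenzyl)oxy]-1-phenyldec-9-en-5-one; 13 acetaldehyde
Product: 14 (3R,5R,7R)-5-hydroxy-7-[(4-methoxybenzyl)oxy]-1-phenyldec-9-en-3-yl acetate
Conditions: SmI2 (25 mol %), freshly distilled 13 (excess), THF, −10 °C
Reagents that add atoms: none
Why: Evans–Tishchenko reduction, in which the C8' hydroxyl forms a hemiacetal with acetaldehyde that is held together with the ketone on trivalent samarium and hands over its hydride through a chair-like bicyclic transition state, which should set C6' (R) 1,3-anti to C8' (hence syn to C4') and leave the acetate on O8' only.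

Step 7
Reactants: 14 (3R,5R,7R)-5-hydroxy-7-[(4-methoxybenzyl)oxy]-1-phenyldec-9-en-3-yl acetate
Product: 15 (3R,5R,7R)-5-[(tert-butyldimethylsilyl)oxy]-7-[(4-methoxybenzyl)oxy]-1-phenyldec-9-en-3-yl acetate
Conditions: TBSOTf, 2,6-lutidine, CH2Cl2, −78 to 0 °C
Reagents that add atoms: tert-butyldimethylsilyl triflate, CC(C)(C)[Si](C)(C)OS(=O)(=O)C(F)(F)F
Why: Silylation with a silyl triflate and a hindered pyridine base is fast at low temperature and should cap O6' before the neighbouring acetate can migrate.

Step 8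
Reactants: 15 (3R,5R,7R)-5-[(tert-butyldimethylsilyl)oxy]-7-[(4-methoxybenzyl)oxy]-1-phenyldec-9-en-3-yl acetate
Product: 16 (3R,5R,7R)-5-[(tert-butyldimethylsilyl)oxy]-7-hydroxy-1-phenyldec-9-en-3-yl acetate
Conditions: DDQ, CH2Cl2/pH 7 buffer (10:1), 0 °C
Reagents that add atoms: none
Why: Oxidative PMB cleavage (benzylic hydride abstraction, then hydrolysis of the oxocarbenium ion) frees O4', and acetate, TBS ether, phenyl ring and terminal alkene are not oxidised under buffered conditions.

**Fragment B**

Step 9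
Reactants: 17 propane-1,3-diol
Product: 18 3-[(4-methoxybenzyl)oxy]propan-1-ol
Conditions: NaH (1 equiv), PMBCl (1 equiv), 17 (3 equiv), nBu4NI (cat.), THF/DMF, 0 °C to rt
Reagents that add atoms: 4-methoxybenzyl chloride, COc1ccc(CCl)cc1
Why: Williamson mono-etherification, biased towards the mono-ether by an excess of the cheap diol.

Step 10
Reactants: 18 3-[(4-methoxybenzyl)oxy]propan-1-ol
Product: 19 3-[(4-methoxybenzyl)oxy]propanal
Conditions: TEMPO (cat.), PhI(OAc)2, CH2Cl2, rt
Reagents that add atoms: none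
Why: Oxoammonium-mediated alcohol oxidation stops at the aldehyde and is non-basic, so the β-alkoxy aldehyde should not eliminate.

Step 11
Reactants: 19 3-[(4-methoxybenzyl)oxy]propanal; 6 vinylmagnesium bromide
Product: 20 (±)-5-[(4-methoxybenzyl)oxy]pent-1-en-3-ol
Conditions: THF, −78 to 0 °C; aq NH4Cl
Reagents that add atoms: none
Why: Grignard 1,2-addition forms C6–C1'; no stereocontrol is sought because the racemate is resolved in the next step.

Step 12
Reactants: 20 (±)-5-[(4-methoxybenzyl)oxy]pent-1-en-3-ol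
Product: 21 (3S)-5-[(4-methoxybenzyl)oxy]pent-1-en-3-ol
Conditions: Ti(OiPr)4 (cat.), D-(−)-diisopropyl tartrate (cat.), tBuOOH (0.6 equiv), 4 Å MS, CH2Cl2, −20 °C
Reagents that add atoms: none
Why: Sharpless kinetic resolution, in which the titanium D-tartrate catalyst epoxidises the (R)-alcohol much faster, so running slightly past half conversion should leave the (S)-alcohol (future C6) in high enantiomeric purity and easily separable from the polar epoxy alcohol.

**Union and endgame**

Step 13
Reactants: 21 (3S)-5-[(4-methoxybenzyl)oxy]pent-1-en-3-ol; 22 dichlorodiisopropylsilane; 16 (3R,5R,7R)-5-[(tert-butyldimethylsilyl)oxy]-7-hydroxy-1-phenyldec-9-en-3-yl acetate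
Product: 24 (3R,5S,7R)-5-[(tert-butyldimethylsilyl)oxy]-7-{[diisopropyl({(3S)-5-[(4-methoxybenzyl)oxy]pent-1-en-3-yl}oxy)silyl]oxy}-1-phenyldec-9-en-3-yl acetate (mixed silaketal diene), via alkoxychlorosilane 23 (not isolated)
Conditions: 22 (1.2 equiv), imidazole, CH2Cl2, 0 °C, slow addition of 21 (1.2 equiv); then 16 (1.0 equiv), imidazole, DMAP (cat.), DMF, rt
Reagents that add atoms: none
Why: Stepwise nucleophilic substitution at silicon, where the two isopropyl groups make the second chloride of 22 far slower to leave than the first, so 23 can be built up from the cheaper alcohol before 16 is added, giving the unsymmetrical bis(alkoxy)silane without touching a stereocentre.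

Step 14
Reactants: 24 mixed silaketal diene
Product: 25 (4S,5Z,8R)-8-{(2S,4R)-4-acetoxy-2-[(tert-butyldimethylsilyl)oxy]-6-phenylhexyl}-2,2-diisopropyl-4-{2-[(4-methoxybenzyl)oxy]ethyl}-1,3-dioxa-2-silacyclooct-5-ene
Conditions: RuCl2(=CHPh)(H2IMes)(PCy3) (second-generation Grubbs catalyst, 10 mol % in portions), 1,4-benzoquinone (10 mol %), CH2Cl2 (0.001 M), reflux, Ar sparge
Reagents that add atoms: none
Why: Temporary silicon-tethered ring-closing olefin metathesis, in which the ruthenium benzylidene should first exchange with the unhindered vinyl group on the C4' side, and the new alkylidene then undergoes intramolecular [2+2] cycloaddition with the allylic vinyl group at C6 and cycloreversion, expelling ethene and forming C1'=C2'. The closest known reaction type is the metathesis of mixed bis(alkoxy)silanes of an allylic and a homoallylic alcohol to 1,3-dioxa-2-silacyclooct-5-enes. The one new ring (Si, O, C6, C1', C2', C3', C4', O) closes as an eight-membered ring with both alkene carbons endocyclic. No stereocentre is created, since C6, C4', C6' and C8' are spectators and only the alkene geometry is decided. The cis geometry rests on ring size, because the trans isomer of this medium ring is the more strained one and the reversible catalyst can drain material to the cis ring; cyclisation should beat oligomerisation through millimolar dilution, removal of ethene and the angle compression by the two isopropyl groups on silicon. None of the ester or ether groups binds to or is attacked by the catalyst, and benzoquinone suppresses ruthenium hydride alkene migration.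

Step 15
Reactants: 25 cyclic silaketal
Product: 26 (4S,5Z,8R)-8-{(2S,4R)-4-acetoxy-2-[(tert-butyldimethylsilyl)oxy]-6-phenylhexyl}-4-(2-hydroxyethyl)-2,2-diisopropyl-1,3-dioxa-2-silacyclooct-5-ene
Conditions: DDQ, CH2Cl2/pH 7 buffer (10:1), 0 °C
Reagents that add atoms: none
Why: Oxidative PMB cleavage as in step 8, with the buffer neutralising the acidic hydroquinone so that silaketal and TBS ether should survive, and the allylic silyl ether being far less electron-rich than the PMB group.

Step 16
Reactants: 26 primary alcohol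
Product: 27 (4S,5Z,8R)-8-{(2S,4R)-4-acetoxy-2-[(tert-butyldimethylsilyl)oxy]-6-phenylhexyl}-2,2-diisopropyl-4-(2-oxoethyl)-1,3-dioxa-2-silacyclooct-5-ene
Conditions: TEMPO (cat.), PhI(OAc)2, CH2Cl2, rt
Reagents that add atoms: none
Why: Oxoammonium oxidation of the primary alcohol to the C4 aldehyde runs without base, which avoids β-elimination of the C6 silyloxy group and leaves the cis alkene alone.

Step 17
Reactants: 27 aldehyde
Product: 28 methyl (2Z)-4-[(4S,5Z,8R)-8-{(2S,4R)-4-acetoxy-2-[(tert-butyldimethylsilyl)oxy]-6-phenylhexyl}-2,2-diisopropyl-1,3-dioxa-2-silacyclooct-5-en-4-yl]but-2-enoate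
Conditions: (CF3CH2O)2P(O)CH2CO2Me, KN(SiMe3)2, 18-crown-6, THF, −78 °C; then 27
Reagents that add atoms: methyl bis(2,2,2-trifluoroethyl)phosphonoacetate, COC(=O)CP(=O)(OCC(F)(F)F)OCC(F)(F)F
Why: Still–Gennari variant of the Horner–Wadsworth–Emmons olefination, in which the electron-poor phosphonate with a dissociated potassium ion eliminates from the kinetic adduct faster than that adduct reverts, so the Z-enoate (C3=C4) should form, and at −78 °C the stabilised anion is too weak a base to attack the acetate.

Step 18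
Reactants: 28 Z-enoate
Product: 30 (6S)-6-[(1Z,4R,6R,8R)-8-acetoxy-4,6-dihydroxy-10-phenyldec-1-en-1-yl]-5,6-dihydro-2H-pyran-2-one, via seco trihydroxy ester 29 (not isolated)
Conditions: HF·pyridine, THF, 0 °C to rt
Reagents that add atoms: none
Why: Fluoride cleavage of all three Si–O bonds in mildly acidic medium followed by spontaneous 6-exo-trig lactonisation of the C6 hydroxyl onto the Z-ester (the C4' hydroxyl would need a ten-membered ring), with an acidic rather than basic medium chosen to suppress O8' to O6' acetyl migration.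

**Compound list**

1 | 2-methyl-1,3-dithiane | CC1SCCCS1 | starting material
2 | (S)-epichlorohydrin | ClC[C@@H]1CO1 | starting material
3 | 2-lithio-2-methyl-1,3-dithiane | [Li]C1(C)SCCCS1 | intermediate
4 | lithium (2S)-1-chloro-3-(2-methyl-1,3-dithian-2-yl)propan-2-olate | [Li]O[C@H](CCl)CC1(C)SCCCS1 | intermediate
5 | (S)-2-methyl-2-(oxiran-2-ylmethyl)-1,3-dithiane | CC1(SCCCS1)C[C@H]2CO2 | intermediate
6 | vinylmagnesium bromide | C=C[Mg]Br | starting material
7 | (2R)-1-(2-methyl-1,3-dithian-2-yl)pent-4-en-2-ol | CC1(SCCCS1)C[C@H](O)CC=C | intermediate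
8 | 2-{(2R)-2-[(4-methoxybenzyl)oxy]pent-4-en-1-yl}-2-methyl-1,3-dithiane | CC1(SCCCS1)C[C@H](OCc2ccc(OC)cc2)CC=C | intermediate
9 | (4R)-4-[(4-methoxybenzyl)oxy]hept-6-en-2-one | CC(=O)C[C@H](OCc1ccc(OC)cc1)CC=C | intermediate
10 | 3-phenylpropanal | O=CCCc1ccccc1 | starting material
11 | dibutyl({(4R)-4-[(4-methoxybenzyl)oxy]hepta-1,6-dien-2-yl}oxy)borane | C=C(OB(CCCC)CCCC)C[C@H](OCc1ccc(OC)cc1)CC=C | intermediate
12 | (3R,7R)-3-hydroxy-7-[(4-methoxybenzyl)oxy]-1-phenyldec-9-en-5-one | O[C@H](CCc1ccccc1)CC(=O)C[C@H](OCc1ccc(OC)cc1)CC=C | intermediate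
13 | acetaldehyde | CC=O | starting material
14 | (3R,5R,7R)-5-hydroxy-7-[(4-methoxybenzyl)oxy]-1-phenyldec-9-en-3-yl acetate | CC(=O)O[C@H](CCc1ccccc1)C[C@H](O)C[C@H](OCc1ccc(OC)cc1)CC=C | intermediate
15 | (3R,5R,7R)-5-[(tert-butyldimethylsilyl)oxy]-7-[(4-methoxybenzyl)oxy]-1-phenyldec-9-en-3-yl acetate | CC(=O)O[C@H](CCc1ccccc1)C[C@H](O[Si](C)(C)C(C)(C)C)C[C@H](OCc1ccc(OC)cc1)CC=C | intermediate
16 | (3R,5R,7R)-5-[(tert-butyldimethylsilyl)oxy]-7-hydroxy-1-phenyldec-9-en-3-yl acetate | CC(=O)O[C@H](CCc1ccccc1)C[C@H](O[Si](C)(C)C(C)(C)C)C[C@H](O)CC=C | intermediate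
17 | propane-1,3-diol | OCCCO | starting material
18 | 3-[(4-methoxybenzyl)oxy]propan-1-ol | OCCCOCc1ccc(OC)cc1 | intermediate
19 | 3-[(4-methoxybenzyl)oxy]propanal | O=CCCOCc1ccc(OC)cc1 | intermediate
20 | (±)-5-[(4-methoxybenzyl)oxy]pent-1-en-3-ol | OC(C=C)CCOCc1ccc(OC)cc1 | intermediate
21 | (3S)-5-[(4-methoxybenzyl)oxy]pent-1-en-3-ol | O[C@H](C=C)CCOCc1ccc(OC)cc1 | intermediate
22 | dichlorodiisopropylsilane | CC(C)[Si](Cl)(Cl)C(C)C | starting material
23 | chloro(diisopropyl)({(3S)-5-[(4-methoxybenzyl)oxy]pent-1-en-3-yl}oxy)silane | CC(C)[Si](Cl)(C(C)C)O[C@H](C=C)CCOCc1ccc(OC)cc1 | intermediate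
24 | mixed diisopropylsilaketal diene (C8' R, C6' S, C4' R, C6 S) | CC(=O)O[C@H](CCc1ccccc1)C[C@H](O[Si](C)(C)C(C)(C)C)C[C@H](O[Si](C(C)C)(C(C)C)O[C@H](C=C)CCOCc1ccc(OC)cc1)CC=C | intermediate
25 | eight-membered cyclic silaketal with cis C1'=C2' and PMB ether | CC(=O)O[C@H](CCc1ccccc1)C[C@H](O[Si](C)(C)C(C)(C)C)C[C@H]1C/C=C\[C@H](CCOCc2ccc(OC)cc2)O[Si](C(C)C)(C(C)C)O1 | intermediate
26 | cyclic silaketal primary alcohol | CC(=O)O[C@H](CCc1ccccc1)C[C@H](O[Si](C)(C)C(C)(C)C)C[C@H]1C/C=C\[C@H](CCO)O[Si](C(C)C)(C(C)C)O1 | intermediate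
27 | cyclic silaketal C4 aldehyde | CC(=O)O[C@H](CCc1ccccc1)C[C@H](O[Si](C)(C)C(C)(C)C)C[C@H]1C/C=C\[C@H](CC=O)O[Si](C(C)C)(C(C)C)O1 | intermediate
28 | cyclic silaketal methyl (Z)-enoate | CC(=O)O[C@H](CCc1ccccc1)C[C@H](O[Si](C)(C)C(C)(C)C)C[C@H]1C/C=C\[C@H](C/C=C\C(=O)OC)O[Si](C(C)C)(C(C)C)O1 | intermediate
29 | methyl (2Z,5S,6Z,9R,11R,13R)-13-acetoxy-5,9,11-trihydroxy-15-phenylpentadeca-2,6-dienoate | CC(=O)O[C@H](CCc1ccccc1)C[C@H](O)C[C@H](O)C/C=C\[C@@H](O)C/C=C\C(=O)OC | intermediate
30 | (6S)-6-[(1Z,4R,6R,8R)-8-acetoxy-4,6-dihydroxy-10-phenyldec-1-en-1-yl]-5,6-dihydro-2H-pyran-2-one | CC(=O)O[C@H](CCc1ccccc1)C[C@H](O)C[C@H](O)C/C=C\[C@@H]1CC=CC(=O)O1 | target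

**Count and risks**

Total step count: 18 (fragment A 8, fragment B 4, union and endgame 6). Longest linear sequence: 14 (steps 1–8 and 13–18).

Step 14 carries the highest risk. Ring closure may be outrun by intermolecular metathesis, because the C1' vinyl group is a branched allylic silyl ether and the two carbinol substituents end up on opposite faces of the medium ring. The long Si–O bonds also soften the strain penalty of a trans alkene, so geometrical purity may erode. The fallback gives up metathesis and makes C1'=C2' by a salt-free Wittig reaction, setting out from 16 and 21.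
- Silylation of 16 (Et3SiCl, imidazole) gives the triethylsilyl ether F1, and ozonolysis with NaBH4 work-up gives the primary alcohol F2.
- I2/PPh3/imidazole gives the iodide F3, and PPh3 (iPr2NEt, MeCN, 80 °C) gives the phosphonium iodide F4.
- In parallel, 21 is converted into its triethylsilyl ether F6 and cleaved (OsO4 cat., NaIO4, 2,6-lutidine) to the α-silyloxy aldehyde F7.
- NaN(SiMe3)2 (THF, −78 °C) turns F4 into the ylide F5, which should add to F7 under kinetic control to give the cis alkene F8.
- PPTS in MeOH removes only the two triethylsilyl groups to give the diol F9. Bridging F9 with 22 (imidazole, dilute CH2Cl2/DMF) comes back to the route at 25.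

Step 13 may suffer from scrambling at silicon. Possible failure processes are double substitution by 21, hydrolysis of the chlorosilane before the second alcohol arrives, and sluggish attack by the hindered C4' hydroxyl. The fallback replaces the double chloride displacement by a hydridosilane that can be purified and is activated only when needed. It sets out from 21.
- Chlorodiisopropylsilane and imidazole give the alkoxy(hydrido)silane F10.
- N-Bromosuccinimide (CH2Cl2, 0 °C) converts the Si–H bond into the bromosilane F11.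
- Addition of 16 with Et3N and DMAP comes back to the route at 24.

Step 17 may fail through base-induced β-elimination of the allylic silyloxy group from the aldehyde and through incomplete Z selectivity, and an E-ester cannot lactonise. The fallback avoids any olefination geometry by closing the ring first and introducing C3=C4 by elimination inside it. It sets out from 27.
- A Reformatsky addition (methyl bromoacetate, activated Zn, THF) gives the β-hydroxy ester F12 as an inconsequential epimer mixture.
- Ac2O/pyridine at 0 °C gives the β-acetoxy ester F13.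
- HF·pyridine removes all silicon with lactonisation to the 4-acetoxy δ-lactone F14.
- Brief treatment with Et3N (CH2Cl2, 0 °C) eliminates acetic acid, which within the six-membered ring can only give the cis alkene, and comes back to the route at 30.

**Further compounds**

F1 | step 14 | triethylsilyl ether of 16 | CC(=O)O[C@H](CCc1ccccc1)C[C@H](O[Si](C)(C)C(C)(C)C)C[C@H](O[Si](CC)(CC)CC)CC=C
F2 | step 14 | C2' primary alcohol | CC(=O)O[C@H](CCc1ccccc1)C[C@H](O[Si](C)(C)C(C)(C)C)C[C@H](O[Si](CC)(CC)CC)CCO
F3 | step 14 | C2' iodide | CC(=O)O[C@H](CCc1ccccc1)C[C@H](O[Si](C)(C)C(C)(C)C)C[C@H](O[Si](CC)(CC)CC)CCI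
F4 | step 14 | C2' triphenylphosphonium iodide | CC(=O)O[C@H](CCc1ccccc1)C[C@H](O[Si](C)(C)C(C)(C)C)C[C@H](O[Si](CC)(CC)CC)CC[P+](c1ccccc1)(c1ccccc1)c1ccccc1.[I-]
F5 | step 14 | C2' triphenylphosphonium ylide | CC(=O)O[C@H](CCc1ccccc1)C[C@H](O[Si](C)(C)C(C)(C)C)C[C@H](O[Si](CC)(CC)CC)CC=P(c1ccccc1)(c1ccccc1)c1ccccc1
F6 | step 14 | triethylsilyl ether of 21 | CC[Si](CC)(CC)O[C@H](C=C)CCOCc1ccc(OC)cc1
F7 | step 14 | (2S)-4-[(4-methoxybenzyl)oxy]-2-[(triethylsilyl)oxy]butanal | CC[Si](CC)(CC)O[C@H](C=O)CCOCc1ccc(OC)cc1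
F8 | step 14 | acyclic cis alkene with triethylsilyl ethers at O6 and O4' | CC(=O)O[C@H](CCc1ccccc1)C[C@H](O[Si](C)(C)C(C)(C)C)C[C@H](O[Si](CC)(CC)CC)C/C=C\[C@H](CCOCc1ccc(OC)cc1)O[Si](CC)(CC)CC
F9 | step 14 | cis C6,C4' diol | CC(=O)O[C@H](CCc1ccccc1)C[C@H](O[Si](C)(C)C(C)(C)C)C[C@H](O)C/C=C\[C@H](CCOCc1ccc(OC)cc1)O
F10 | step 13 | diisopropyl({(3S)-5-[(4-methoxybenzyl)oxy]pent-1-en-3-yl}oxy)silane | CC(C)[SiH](C(C)C)O[C@H](C=C)CCOCc1ccc(OC)cc1
F11 | step 13 | bromo(diisopropyl)({(3S)-5-[(4-methoxybenzyl)oxy]pent-1-en-3-yl}oxy)silane | CC(C)[Si](Br)(C(C)C)O[C@H](C=C)CCOCc1ccc(OC)cc1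
F12 | step 17 | cyclic silaketal β-hydroxy ester (C4 epimers) | CC(=O)O[C@H](CCc1ccccc1)C[C@H](O[Si](C)(C)C(C)(C)C)C[C@H]1C/C=C\[C@H](CC(O)CC(=O)OC)O[Si](C(C)C)(C(C)C)O1
F13 | step 17 | cyclic silaketal β-acetoxy ester (C4 epimers) | CC(=O)O[C@H](CCc1ccccc1)C[C@H](O[Si](C)(C)C(C)(C)C)C[C@H]1C/C=C\[C@H](CC(CC(=O)OC)OC(C)=O)O[Si](C(C)C)(C(C)C)O1
F14 | step 17 | 4-acetoxy δ-lactone diol (C4 epimers) | CC(=O)O[C@H](CCc1ccccc1)C[C@H](O)C[C@H](O)C/C=C\[C@@H]1CC(CC(=O)O1)OC(C)=O
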